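**Strategy.** The plan rests on cutting the O1–C8a bond of lactone ring B. Ring B (O1, C2, C3, C4, C4a, C8a) is a 3-phenylindan-1-one plus one oxygen atom. With O1 deleted and C2 joined to C8a, stereocentre C4 becomes C3 of a five-membered aryl ketone, which asymmetric hydroacylation supplies as one enantiomer. A Baeyer–Villiger oxidation then shifts C8a from carbon to oxygen, so a single operation installs O1 and enlarges the carbocycle to the six-membered lactone without disturbing C4. The precursor is (3S)-4,6-bis(benzyloxy)-3-phenylindan-1-one, which holds no second ketone. Its benzyl ethers are kept for the C8 acylation, where they shield C6, and leave last by neutral hydrogenolysis.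

Key step: step 4

Assumption: (S)-BINAP is taken to deliver the 3S ketone. The sense of induction is checked on the first batch, and (R)-BINAP is used instead if it proves opposite, with nothing else changed.

Step 1
Reactants: 1 3,5-bis(benzyloxy)benzaldehyde
Product: 2 3,5-bis(benzyloxy)-2-bromobenzaldehyde
Conditions: NBS (1.0 equiv), MeCN, 0 °C to rt, dark
Reagents that add atoms: N-bromosuccinimide, O=C1CCC(=O)N1Br
Why: Electrophilic aromatic bromination with NBS in a polar solvent attacks C2, which is para to one benzyloxy group and ortho to the other, while C4 is buried between both ethers, and one equivalent of reagent at low temperature stops at the monobromide, as is well known for 3,5-dialkoxybenzaldehydes.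

Step 2
Reactants: 2 3,5-bis(benzyloxy)-2-bromobenzaldehyde; 3 4,4,5,5-tetramethyl-2-(1-phenylethenyl)-1,3,2-dioxaborolane
Product: 4 3,5-bis(benzyloxy)-2-(1-phenylethenyl)benzaldehyde
Conditions: Pd(OAc)2 (3 mol %), SPhos (6 mol %), K3PO4, toluene/H2O, 80 °C
Reagents that add atoms: none
Why: Suzuki–Miyaura coupling: the electron-rich bulky biaryl phosphine lets zerovalent palladium insert into the C–Br bond flanked by CHO and OBn and speeds transmetalation enough to outrun protodeboronation of the α-substituted vinylboronate, while aldehyde and benzyl ethers are inert to the mild phosphate base.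

Step 3
Reactants: 4 3,5-bis(benzyloxy)-2-(1-phenylethenyl)benzaldehyde
Product: 5 (3S)-4,6-bis(benzyloxy)-3-phenylindan-1-one
Conditions: Rh(cod)2BF4 (5 mol %), (S)-BINAP (5.5 mol %), activated with H2 then purged with Ar, CH2Cl2, rt
Reagents that add atoms: none
Why: Rhodium-catalysed asymmetric intramolecular alkene hydroacylation, known for 2-(1-substituted ethenyl)benzaldehydes: cationic monovalent rhodium inserts into the formyl C–H bond, the hydride is delivered to the phenyl-bearing alkene carbon on the face left open by the C2-symmetric BINAP pocket (this sets C3 as S), and reductive elimination joins the acyl carbon to the terminal CH2 to close the five-membered ketone.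

Step 4
Reactants: 5 (3S)-4,6-bis(benzyloxy)-3-phenylindan-1-one
Product: 7 (4S)-5,7-bis(benzyloxy)-4-phenylchroman-2-one, via Criegee adduct 6 (not isolated)
Conditions: mCPBA (2.5 equiv), TsOH·H2O (1.0 equiv), CH2Cl2, 0–5 °C, dark
Reagents that add atoms: meta-chloroperoxybenzoic acid (mCPBA), OOC(=O)c1cccc(Cl)c1
Why: The acid-activated ketone of 5 takes up the peracid at C1 to give Criegee adduct 6, and loss of 3-chlorobenzoate from its O–O bond is concerted with a 1,2-shift of aryl carbon C7a (C8a of the product) from C1 to oxygen. This is the Baeyer–Villiger oxidation of 3-arylindan-1-ones to 4-aryl-3,4-dihydrocoumarins, a known transformation under mCPBA and a sulfonic acid. Ring B is formed not by cyclisation but by ring expansion: the oxygen atom enters the C1–C7a bond and the five-membered ketone becomes the six-membered aryl lactone. No stereocentre is created; C3 of 5 is β to the carbonyl, is not the enolisable position and loses no bond, so it should arrive unchanged as C4 (S) of 7. The selectivity needed is migration of C7a instead of the C2 methylene, and it rests on the intrinsic order aryl above primary alkyl (the π system bridges the electron-poor oxygen in the transition state); both benzyloxy groups are meta to C7a and lend no extra push, which is why the risk of the route sits here. Chemoselectivity is secured by the design of 5, which has one ketone, no alkene and a ring deactivated by its carbonyl, and by low temperature and a small excess of peracid, since the ring of 7 is the more oxidisable one.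

Step 5
Reactants: 7 (4S)-5,7-bis(benzyloxy)-4-phenylchroman-2-one; 8 3-phenylpropanoic acid
Product: 10 (4S)-5,7-bis(benzyloxy)-4-phenyl-8-(3-phenylpropanoyl)chroman-2-one, via mixed anhydride 9 (not isolated)
Conditions: 8 (1.3 equiv), (CF3CO)2O (1.2 equiv), CH2Cl2, 0 °C, 30 min; then 7, 0 °C to rt
Reagents that add atoms: trifluoroacetic anhydride, O=C(OC(=O)C(F)(F)F)C(F)(F)F (its CF3CO group is found in 9 only, not in 10)
Why: Friedel–Crafts acylation by an acyl trifluoroacetate, a known Lewis-acid-free method for alkoxyarenes: C8 is para to the C5 ether and ortho to the C7 ether and has the tied-back ring oxygen as one neighbour, whereas C6 lies between two benzyloxy groups of which the C5 one is forced by the C4 substituent to point its CH2 at C6, the same bias that sends electrophiles to C8 of other 5,7-dialkoxybenzopyrans, and the mild medium spares benzyl ethers, lactone and C4 and is too weak to cyclise the acyl donor onto its own phenyl ring.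

Step 6
Reactants: 10 (4S)-5,7-bis(benzyloxy)-4-phenyl-8-(3-phenylpropanoyl)chroman-2-one
Product: 11 (4S)-5,7-dihydroxy-4-phenyl-8-(3-phenylpropanoyl)chroman-2-one (target)
Conditions: H2 (1 atm), 10% Pd/C, EtOAc, rt, stopped after uptake of two equivalents
Reagents that add atoms: none
Why: Catalytic hydrogenolysis of aryl benzyl ethers under neutral conditions: the ketone, once hydrogen-bonded to the freed C7 hydroxyl on a trioxygenated ring, resists reduction as in standard dihydrochalcone syntheses, C4 carries no cleavable C–O bond, and the aprotic non-nucleophilic solvent keeps the lactone closed so that it cannot reopen and reclose on the C5 hydroxyl, which would turn the 8-acyl into the 6-acyl isomer.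

Compound list
1 | 3,5-bis(benzyloxy)benzaldehyde | O=Cc1cc(OCc2ccccc2)cc(OCc2ccccc2)c1 | starting material
2 | 3,5-bis(benzyloxy)-2-bromobenzaldehyde | O=Cc1cc(OCc2ccccc2)cc(OCc2ccccc2)c1Br | intermediate
3 | 4,4,5,5-tetramethyl-2-(1-phenylethenyl)-1,3,2-dioxaborolane | C=C(B1OC(C)(C)C(C)(C)O1)c1ccccc1 | starting material
4 | 3,5-bis(benzyloxy)-2-(1-phenylethenyl)benzaldehyde | O=Cc1cc(OCc2ccccc2)cc(OCc2ccccc2)c1C(=C)c1ccccc1 | intermediate
5 | (3S)-4,6-bis(benzyloxy)-3-phenylindan-1-one | O=C1C[C@@H](c2ccccc2)c2c(OCc3ccccc3)cc(OCc3ccccc3)cc21 | intermediate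
6 | (3S)-4,6-bis(benzyloxy)-1-hydroxy-3-phenylindan-1-yl 3-chloroperoxybenzoate (Criegee adduct, C1 undefined) | OC1(OOC(=O)c2cccc(Cl)c2)C[C@@H](c2ccccc2)c2c(OCc3ccccc3)cc(OCc3ccccc3)cc21 | intermediate
7 | (4S)-5,7-bis(benzyloxy)-4-phenylchroman-2-one | O=C1C[C@@H](c2ccccc2)c2c(OCc3ccccc3)cc(OCc3ccccc3)cc2O1 | intermediate
8 | 3-phenylpropanoic acid | OC(=O)CCc1ccccc1 | starting material
9 | 3-phenylpropanoic trifluoroacetic anhydride | O=C(CCc1ccccc1)OC(=O)C(F)(F)F | intermediate
10 | (4S)-5,7-bis(benzyloxy)-4-phenyl-8-(3-phenylpropanoyl)chroman-2-one | O=C1C[C@@H](c2ccccc2)c2c(OCc3ccccc3)cc(OCc3ccccc3)c(C(=O)CCc3ccccc3)c2O1 | intermediate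
11 | (4S)-5,7-dihydroxy-4-phenyl-8-(3-phenylpropanoyl)chroman-2-one | O=C1C[C@@H](c2ccccc2)c2c(O)cc(O)c(C(=O)CCc3ccccc3)c2O1 | target

Total step count: 6. Longest linear sequence: 6 (1 to 11).

Steps most likely to fail

Risk 1, step 4. Peracid addition to the conjugated aryl ketone may be slow. Electrophilic oxidation of the electron-rich ring, mainly after lactone formation, or competing methylene migration could then erode the outcome. The fallback sets out from 3 and comes back at 7, and it buys the phenol oxygen instead of inserting it.
- Commercial 3,5-bis(benzyloxy)phenol is iodinated next to the hydroxyl (NIS, CH2Cl2, −20 °C) to give 3,5-bis(benzyloxy)-2-iodophenol F1.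
- Suzuki–Miyaura coupling of F1 with 3 (Pd(OAc)2, SPhos, K3PO4, toluene/H2O) gives 3,5-bis(benzyloxy)-2-(1-phenylethenyl)phenol F2.
- Palladium-catalysed asymmetric intramolecular hydroesterification of F2 (Pd(OAc)2, a P-chiral bisphosphine of the WingPhos type, CO, acid co-catalyst) is a known entry to 4-aryl-3,4-dihydrocoumarins. It adds hydrogen at the phenyl-bearing carbon and closes the lactone through the phenol to reach 7.

Risk 2, step 3. The acyl rhodium hydride may decarbonylate, or facial discrimination may be poor, because the alkene is twisted between a phenyl ring and the neighbouring benzyloxy group. The fallback sets out from 2 and comes back at 5, and it closes the ring by C–C bond formation at the aryl bromide.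
- Addition of (E)-2-phenylethenylmagnesium bromide to 2 (THF, −78 °C) gives racemic (E)-1-[3,5-bis(benzyloxy)-2-bromophenyl]-3-phenylprop-2-en-1-ol F3.
- Oxidation with MnO2 gives the chalcone (E)-1-[3,5-bis(benzyloxy)-2-bromophenyl]-3-phenylprop-2-en-1-one F4.
- An enantioselective intramolecular reductive Heck cyclisation of F4 gives 5. The conditions are Pd(OAc)2, a chiral bisphosphine of the MeO-BIPHEP family with the antipode chosen for 3S, and 1,8-bis(dimethylamino)naphthalene as base and hydride donor, in DMF at 100 °C. The reaction is known for 2'-halo- and 2'-sulfonyloxychalcones.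

Risk 3, step 5. The acidic medium may cause loss or carbon migration of benzyl groups, or attack at the doubly flanked C8 may be sluggish. The fallback sets out from 7 and comes back at 11, with deprotection first and acylation of the free resorcinol last.
- Hydrogenolysis of 7 (H2, 10% Pd/C, EtOAc) gives (4S)-5,7-dihydroxy-4-phenylchroman-2-one F5.
- F5 is C-acylated with 8 in BF3·OEt2 at about 70 °C, the classical method for acylphloroglucinols and dihydrochalcones.
- Related 5,7-dihydroxy-4-substituted coumarins are acylated mainly at C8. Material acylated at C6 is removed by chromatography to leave 11.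

Further compounds
F1 | step 4 | 3,5-bis(benzyloxy)-2-iodophenol | Oc1cc(OCc2ccccc2)cc(OCc2ccccc2)c1I
F2 | step 4 | 3,5-bis(benzyloxy)-2-(1-phenylethenyl)phenol | C=C(c1ccccc1)c1c(O)cc(OCc2ccccc2)cc1OCc1ccccc1
F3 | step 3 | (E)-1-[3,5-bis(benzyloxy)-2-bromophenyl]-3-phenylprop-2-en-1-ol (racemic) | OC(/C=C/c1ccccc1)c1cc(OCc2ccccc2)cc(OCc2ccccc2)c1Br
F4 | step 3 | (E)-1-[3,5-bis(benzyloxy)-2-bromophenyl]-3-phenylprop-2-en-1-one | O=C(/C=C/c1ccccc1)c1cc(OCc2ccccc2)cc(OCc2ccccc2)c1Br
F5 | step 5 | (4S)-5,7-dihydroxy-4-phenylchroman-2-one | O=C1C[C@@H](c2ccccc2)c2c(O)cc(O)cc2O1
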